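Amounts first: you charge 20 mM of starting material and 20.0 mM of reagent, and you want to know how much target stands after 3.0 h in each of the three flasks, two of which take one charge slowly.

| flask | starting material | reagent | base | remark | time |
|---|---|---|---|---|---|
| alder | 20 mM | 20 mM | 0.40 mM | run made earlier |  |
| oak | 10 mM | 20 mM | 0.40 mM | run made earlier |  |
| elm | 40 mM | 20 mM | 0.40 mM | run made earlier |  |
| larch | 20 mM | 10 mM | 0.40 mM | run made earlier |  |
| eta | 20 mM | 20.0 mM | 0.400 mM | everything together at the start | 3.0 h |
| delta | 20 mM | 20.0 mM (fed, over 40 min) | 0.400 mM | all else is in the flask from the start; the feed brings no volume worth counting | 3.0 h |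
| theta | 20 mM (fed, over 40 min) | 20.0 mM | 0.400 mM | all else is in the flask from the start; the feed brings no volume worth counting | 3.0 h |

- alder (time / h: target / %, starting material / %): 0.250: 3.6, 28.6; 0.833: 6.6, 11.3; 1.33: 7.4, 6.1; 2.00: 10.0, 5.7; 3.00: 12.6, 2.5
- oak (time / min: target / %, starting material / %): 10.0: 2.2, 47.4; 25.0: 4.6, 30.1; 50.0: 6.6, 18.3; 80.0: 8.1, 10.5; 120: 11.0, 8.5
- elm (time / min: target / %, starting material / %): 10.0: 1.8, 22.1; 25.0: 2.4, 9.5; 50.0: 4.9, 6.2; 80.0: 5.0, 2.4; 120: 8.0, 0.5
- larch (time / min: target / %, starting material / %): 10.0: 1.5, 33.4; 25.0: 0.6, 20.8; 50.0: 3.5, 12.5; 80.0: 3.8, 7.0; 120: 3.1, 6.5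

(standard deviation of a reading: 1 percentage point)

- a species is counted by the starting material in it: one self-condensation product counts as two
- the numbers in the tables scatter by 1 percentage point (one standard deviation)
- on the list of suspects stand: starting material + reagent + by-product -> target + 2 by-product; starting material + reagent -> target + by-product; base + by-product <-> salt; starting material <-> dormant form; 2 starting material -> self-condensation product

1. the flask with the highest amount of target, in percent of the starting material charged ("all alike" if they lie within 1.5 percentage points) (eta / delta / theta / all alike)
2. final target, as a percentage of the starting material charged, in eta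
3. final target, as a percentage of the starting material charged, in delta
4. final target, as a percentage of the starting material charged, in theta

Read the four earlier runs at one moment, 50.0 min. Turn the starting material left into mM, and let k be the rise of one over that amount, per minute, from its start.

| run | starting material charged | reagent | left | k |
|---|---|---|---|---|
| oak | 10 mM | 20 mM | 1.83 mM | 0.00893 /mM/min |
| alder | 20 mM | 20 mM | 2.26 mM | 0.00785 /mM/min |
| elm | 40 mM | 20 mM | 2.48 mM | 0.00756 /mM/min |
| larch | 20 mM | 10 mM | 2.50 mM | 0.00700 /mM/min |

Down the first three rows the charge grows, yet k barely moves, so the loss follows the square of the amount, as self-condensation should. Larch, with less reagent, lies close to alder, so I take the mean, 0.00784 /mM/min, as a reading.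

Reagent can be frozen: with one reagent used per target, alder's last reading of target leaves about 87.4% of it, so I compare the flasks by the starting material they hold.

Now freeze the starting material in theta. The feed brings 0.500 mM/min, and the amount stops rising at the holding level, where k times its square equals the feed rate: 7.99 mM, a steady state. It takes about 16.0 min to arrive, shorter than the feed. Eta has fallen to 2.75 mM by the end of that feed, so theta's holding level is 2.91 times eta's amount. Delta has its full reagent at the end of its feed, with about eta's amount of starting material. My order is theta, eta, delta.

The forecast says theta, with 12.5% in eta, 6.7% in delta and 16.5% in theta: it has the feed hold the starting material near 7 mM, “lowering self-condensation”. I have 7.99 mM for that level.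

The flasks give 11.3% in eta, 5.05% in delta and 17.0% in theta, so theta leads, as forecast, yet self-condensation product still takes 81.2% there.

    starting material + reagent + by-product → target + 2 by-product (k = 6.10 /M²/s)
    starting material + reagent → target + by-product (k = 0.00258 /M/s)
    base + by-product ⇌ salt, settled at all times (K = 1.80 × 10⁶ /M)
    starting material ⇌ dormant form (K = 0.228, k = 4.84 × 10⁻⁴ /s)
    2 starting material → self-condensation product (k = 0.0697 /M/s)

At the end of theta's feed, 0.667 h, starting material stands at 7.21 mM, near the holding level. By 1.50 h self-condensation has 97% of its turnover behind it, while the step helped by by-product reaches half of its own only at 1.44 h. That step runs at 0.33 of the plain step's rate at 0.573 h and 7.1 times it at 3.00 h. Now stop theta at 50 min: from the holding level, k leaves 24.6% of the charge. The computed flask holds 22.2%.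

The runs stem from a simulated flask for an exercise.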